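5 questions stand for 4 flasks: how much bis adduct each holds at the end, and which holds most.

- the best flask by amount of bis adduct, in percent of the substrate charged; "all alike" if 1.5 percentage points covers them all (teal / red / violet / green / all alike)
- amount of bis adduct at the end, in percent of the substrate charged, teal
- amount of bis adduct at the end, in percent of the substrate charged, red
- amount of bis adduct at the end, in percent of the substrate charged, violet
- amount of bis adduct at the end, in percent of the substrate charged, green

| flask | substrate | partner | temperature | remark | time |
|---|---|---|---|---|---|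
| alder | 0.013 M | 0.017 M | −25 °C | run made earlier |  |
| cedar | 0.013 M | 0.039 M | 25 °C | run made earlier |  |
| ash | 0.019 M | 0.026 M | −25 °C | run made earlier |  |
| teal | 0.013 M | 0.0260 M | −20 °C |  | 30 h |
| red | 0.013 M | 0.0260 M | 40 °C |  | 30 h |
| violet | 0.013 M | 0.0260 M | 70 °C |  | 30 h |
| green | 0.013 M | 0.0260 M | 10 °C |  | 30 h |

alder run (percent of the substrate charged): time / h: bis adduct / % = 3.00: 0; 6.00: 0; 10.0: 0; 12.0: 0; 15.0: 0.4; 20.0: 0

cedar run (percent of the substrate charged): time / min: bis adduct / % = 20.0: 1.5; 40.0: 7.0; 60.0: 11.5; 80.0: 18.3; 90.0: 21.2; 120: 29.6

ash run (percent of the substrate charged): time / h: bis adduct / % = 1.33: 0.1; 2.50: 0; 5.00: 0.2; 10.0: 0.1; 20.0: 0.4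

(scatter of a reading: 0.3 percentage points)



The bis adduct carries two partners on one substrate, so I take the statistical case as the zero of my scale: two equal sites reacting independently, the bis adduct being the square of the share of sites reacted. On that scale cedar's last reading, 29.6 % after 120 min, leaves 45.6 % of its sites free. Counting how its partner falls, I get 0.335 h⁻¹ as the site rate, the share of free sites reacting per hour at 25 °C with c partner at 0.0260 M. Ash, at that same c partner and −25 °C, read 0.4 % after 20.0 h, which gives 0.00316 h⁻¹, or 0.00158 h⁻¹ to 0.00418 h⁻¹ within the scatter.

Green is the flask I bracket. Taking the logarithm of the rate as straight in reciprocal absolute temperature (Arrhenius), green lies a fraction 0.263 of the way from cedar to ash. Its clock is site rate times 30 h. From above, I take the upper ash rate with partner held at its charge (pseudo-first-order), so the share reacted is one minus e to the minus clock, and my estimate of the bis adduct is 91.8 %. From below, I take the lower ash rate with partner falling alongside the sites, so the share is clock over one plus clock, and my estimate of the bis adduct is 50.5 %. Partner does fall, so I keep that form with the middle rate: the clock 2.95 gives 55.8 %. The same form gives teal 1.99 %, red 93.7 % and violet 99.0 %. It counts no side loss, so I leave red and violet unranked.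

The forecast reads “a rate drop of about 1000-fold” between cedar and the cold runs, where my factor is 106. It names violet best, with teal 0.5 %, red 92 %, violet 98 % and green 30 %, which is below my lower bound.

The flasks give red as best, with teal 1.81 %, red 93.8 %, violet 90.1 % and green 60.0 %.

    substrate + partner → single product + released group (k = 6.50 L mol⁻¹ min⁻¹, Ea = 62.0 kJ mol⁻¹)
    partner + single product → bis adduct + released group (k = 5.30 L mol⁻¹ min⁻¹, Ea = 53.0 kJ mol⁻¹)
    single product → decomposed reagent (k = 0.00280 min⁻¹, Ea = 105 kJ mol⁻¹)
    substrate ⇌ dormant form (K = 9.50, k = 0.00960 min⁻¹, Ea = 119 kJ mol⁻¹, ΔH = −17.0 kJ mol⁻¹)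
    (constants at 70 °C)

Green's 60.0 % stands inside my bracket, 4.2 percentage points over my figure. Violet reads 8.9 points under my figure, and after 30.0 h it holds 6.52 % decomposed reagent and 3.06 % dormant form. I run the same site rate on a neighbour flask, teal's charge at 5 °C: it lies a fraction 0.357 of the way from cedar to ash, its clock is 1.90, and the square gives 43.0 %. That neighbour flask holds 46.4 % bis adduct after 30.0 h.

The runs were computed for substances that don't exist; scatter was added.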